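Two chemists stand at this board and argue over what more substrate does to the target at the asked time.

the same everywhere: partner 0.0525 M; reagent 0.125 M

| charge | substrate | capture agent | remark | time |
|---|---|---|---|---|
| epsilon | 0.062 M | 2.5 mM | run made earlier |  |
| beta | 0.74 M | 2.5 mM | run made earlier |  |
| midnight | 0.050 M | 2.50 mM |  | 80 min |
| noon | 0.15 M | 2.50 mM |  | 80 min |
| summer | 0.50 M | 2.50 mM |  | 80 min |

- epsilon (time / min: target / %, substrate / %): 6.00: 0.3, 90.2; 12.0: 1.1, 83.4; 15.0: 1.6, 80.0; 25.0: 3.2, 73.7; 30.0: 3.8, 71.6; 40.0: 5.3, 69.2
- beta (time / min: target / %, substrate / %): 2.00: 0, 96.8; 6.00: 0.2, 92.0; 12.0: 0.3, 89.4; 15.0: 0.2, 89.1; 25.0: 0.8, 88.0; 30.0: 0.6, 88.2; 40.0: 0.3, 87.8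

(readings scatter by 0.5 percentage points)

- [target] at the end for midnight, noon, summer, in this order
- how the row runs (hardly changes / rises, then falls / falls, then rises / falls all the way / rises all the way)

- a species is counted by the substrate in it: one homo product counts as two
- candidate steps: target <-> isomer of the product; reagent + partner -> second intermediate; open intermediate + second intermediate -> target; reagent -> decomposed reagent; 2 open intermediate -> homo product; substrate + reagent -> open intermediate; open intermediate + capture agent -> trapped intermediate
- "hardly changes" means that all values lie within two and a half points (for a concentration: within two and a half percent of the largest)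

The second chemist counts turnovers of the reagent, one reagent for each substrate turned over, and treats the reagent as a tank with two drains. In beta the substrate stalls, at 88.0% after 25.0 min and 87.8% after 40.0 min, and she reads that halt as the end of the limiting reagent. The substrate lost there, 0.0903 M, is then 72.2% of the reagent charge.

The substrate drain grows with c substrate, and she takes the other drain, through partner and decomposition, as not growing with it. The substrate's share is therefore c substrate over c substrate plus a constant. Beta puts that constant at 0.285 M, the crossover charge, the c substrate at which both drains take equal shares.

The target step needs open intermediate and second intermediate together, so she scores each flask by its pair number, the share times the remainder, taking the second intermediate as a fixed part of that remainder. The row scores 0.127, 0.226 and 0.231, so she commits to a rise all the way, with summer barely above noon.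

The first chemist made the forecast and holds a supply view: “More substrate kills the reagent sooner”. It gives 0.0048 M, 0.006 M and 0.0041 M, with the shape rises, then falls. The two part at summer over noon, which is 0.683 in the forecast and 1.02 in the pair number.

The flask gives 0.00614 M, 0.0116 M and 0.0117 M, with the shape rises all the way.

    target ⇌ isomer of the product (K = 2.10, k = 1.50 × 10⁻⁴ s⁻¹)
    reagent + partner → second intermediate (k = 0.00820 M⁻¹ s⁻¹)
    open intermediate + second intermediate → target (k = 0.00480 M⁻¹ s⁻¹)
    reagent → decomposed reagent (k = 2.80 × 10⁻⁴ s⁻¹)
    2 open intermediate → homo product (k = 2.60 × 10⁻⁴ M⁻¹ s⁻¹)
    substrate + reagent → open intermediate (k = 0.00260 M⁻¹ s⁻¹)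
    open intermediate + capture agent → trapped intermediate (k = 0.00140 M⁻¹ s⁻¹)

In summer the reagent is down to 0.036% of its charge after 80.0 min. Target per unit of pair number, reckoned from the crossover charge of 0.285 M, comes to 0.0483 M at midnight, 0.0513 M at noon and 0.0506 M in summer. The pair number peaks at the crossover charge of 0.285 M, which lies between noon and summer, so in her reckoning the forecast's fall has its region above that charge, where summer already stands and where beta's pair number of 0.201 lies below summer's. Beta's target reading after 40.0 min is 0.00222 M, give or take 0.00370 M, against 0.00846 M in summer after 40.0 min.

The readings are simulated with constants of no real substance, noise included.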